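The runs are simulated from invented constants.

**Mean value.** Time does little to Z in the ash run, which is the flask I am asked about: from 6.00 min to 50.0 min the readings stand level, so I replace the curve by its mean, 19.2% of the D charged, good to 0.61 percentage points.

| flask | D | Q | remark | time |
|---|---|---|---|---|
| ash | 5 mM | 1.1 equiv | the very flask that is asked about, followed so far |  |
| alder | 3.4 mM | 1.1 equiv | run made earlier |  |
| flask | 5.0 mM | 1.10 equiv |  | 50 min |

| ash: time / min | ash: Z / % | alder: time / s | alder: Z / % |
|---|---|---|---|
| 4.00 | 25 | 10.0 | 4 |
| 6.00 | 20 | 12.0 | 5 |
| 10.0 | 19 | 20.0 | 12 |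
| 15.0 | 18 | 30.0 | 13 |
| 20.0 | 19 | 50.0 | 18 |
| 30.0 | 19 | 60.0 | 20 |
| 50.0 | 20 | 120 | 20 |

(each reading ± 1.5 percentage points)

- Z that was removed still counts
- additions bring no volume worth counting

- ochre: at 50 min add D, 50.0% of the amount charged, then wait 25 min
- amber: at 50 min add Q, 100% of the amount charged, then wait 25 min
- red: change nothing and wait 25 min more
- grey: at 50 min take out 90% of the Z then present, then wait 25 min

1. Z, in percent of the D first charged, at 50 min
2. the option that brings most further Z ("none" if no option brings more than 2 percentage points) (ochre / amber / red / grey / none)
3. Z present, with what was taken out counted in, in percent of the D first charged, after ochre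
4. Z present, with what was taken out counted in, in percent of the D first charged, after red

**First doubt.** A slow drift would spoil the mean, but the last 3 readings stand above the 3 before them by 0.33 points, less than the 1.2 points that scatter gives such a difference. The reading at 4.00 min lies 3.89 standard deviations above the mean, so I can't dismiss it as scatter, but I keep it out as an early stretch.

**Second doubt.** A level Z might be a stall, yet 0.717 of Q per D charged stays free if each Z takes 2 Q. The alder run, at 3.4 mM, also levels at 20.0%. So I carry the exchange quotient, an apparent equilibrium constant: z times the square of 2z, over the rest 1 − z times the square of the free Q, q − 2z, with q the equivalents of Q. It gives 0.0678. But z enters it steeply: one error up, it is already 0.0778.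

**The forecast.** It gives 19.5% now, 19.5% after red, 22% after ochre, and amber as best, on “equal particle numbers on both sides”, with a quotient of 0.08, above mine. Its amber figure is about 32% and its grey figure about 25%.

**The result.** The flask gives 20.1%, with amber best at 15 points further, 21.1% after ochre and 20.1% after red.

    D + Q ⇌ J + E (K = 1.40, k = 22.0 M⁻¹ s⁻¹)
    E + Q ⇌ J + Z (K = 1.40, k = 8.30 M⁻¹ s⁻¹)
    D ⇌ L (K = 5.90, k = 0.00790 s⁻¹)

**At rest.** The flask has stopped: ten times the time changes nothing, Z stands at 20.1% after 500 min, and the quotient from that Z is 0.0833. Its rest is not one species but D 9.57%, E 13.9% and L 56.5%. Z moves by 5 points at 0.795 equiv or 1.44 equiv of Q, which would put the forecast outside its range.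

**Second flask.** For a neighbouring flask, the same but with 4.40 equiv of Q, I take z near one half, which cancels Z against the rest, so that in this reckoning free and released ligand stand in the ratio √K, and z comes to 45.5%. The simulation gives 54.6%.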